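**Remark on the chemistry:** the target is read as the 2,3-cis (2R,3R) flavan with galloyl esters on O3 and O5 and a free 7-OH. 3,4,5-Tris(benzyloxy)benzoic acid and vinyltriphenylphosphonium bromide are taken as purchased.

## Retrosynthetic overview

- Target ⇐ perbenzylated digallate 16 (hydrogenolysis of ten benzyl ethers) ⇐ cis-(2R,3R) flavan-3-ol 5-O-gallate 15 (esterification of O3 with acid 9).
- 15 ⇐ racemic flavan-3-one 14 by transfer hydrogenation under dynamic kinetic resolution, which sets C2 and C3 together; 14 ⇐ flav-2-ene 12 by hydroboration/oxidation and alcohol oxidation.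
- Ring C is the only ring built (rings A and B are bought as phloroglucinol and a gallic acid derivative). It is closed at C2–C3 by an intramolecular Wittig reaction of a C3 ylide with an aryl gallate carbonyl that becomes C2: 12 ⇐ phosphonium bis-gallate 10.
- Enabling feature: C2 with ring B is a 3,4,5-trioxygenated benzylic carbon, i.e. a galloyl group at lower oxidation level, and C4a of ring A lies between two equivalent oxygens (O1 and O5, with O7 para). A symmetric bis-gallate therefore holds ring B/C2 and the 5-O-gallate as two homotopic esters; whichever is olefinated, the other is already the 5-O-gallate.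
- 10 ⇐ 5-(benzyloxy)resorcinol bis-MOM ether 3 (lithiation between the two oxygens, addition to vinyltriphenylphosphonium bromide, deprotection, double esterification) ⇐ phloroglucinol.

Key step: step 6

## Route

Step 1
Reactants: 1 phloroglucinol (benzene-1,3,5-triol)
Product: 2 5-(benzyloxy)benzene-1,3-diol
Conditions: BnBr (0.3 equiv), K2CO3, DMF, 0 °C to rt; excess 1 recovered
Reagents that add atoms: benzyl bromide, BrCc1ccccc1
Why: Williamson etherification with the triol in excess shifts the statistical distribution towards the monoether, which is separated from recovered 1 and from the diether.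

Step 2
Reactants: 2 5-(benzyloxy)benzene-1,3-diol
Product: 3 1-(benzyloxy)-3,5-bis(methoxymethoxy)benzene
Conditions: NaH, MOMCl, DMF, 0 °C to rt
Reagents that add atoms: chloromethyl methyl ether, COCCl
Why: Williamson-type protection of both phenols as MOM acetals gives groups that direct lithiation and are later removed by acid without touching the benzyl ether.

Step 3
Reactants: 3 1-(benzyloxy)-3,5-bis(methoxymethoxy)benzene; 4 vinyltriphenylphosphonium bromide
Product: 7 {2-[4-(benzyloxy)-2,6-bis(methoxymethoxy)phenyl]ethyl}triphenylphosphonium bromide, via aryllithium 5 (not isolated), via phosphonium ylide 6 (not isolated)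
Conditions: n-BuLi, THF, 0 °C; then 4, −78 to 0 °C; then HBr (33% in AcOH, 1 equiv), 0 °C
Reagents that add atoms: hydrogen bromide, Br
Why: Directed ortho-metalation takes place at the carbon flanked by both MOM ethers, conjugate addition of the aryllithium to the vinylphosphonium salt gives an ylide, and protonation gives the salt that carries C4 and C3 of the target.

Step 4
Reactants: 7 {2-[4-(benzyloxy)-2,6-bis(methoxymethoxy)phenyl]ethyl}triphenylphosphonium bromide
Product: 8 {2-[4-(benzyloxy)-2,6-dihydroxyphenyl]ethyl}triphenylphosphonium bromide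
Conditions: HBr (48% aq, 0.5 equiv), MeOH, 45 °C
Reagents that add atoms: none
Why: Acid-catalysed acetal exchange with methanol removes both MOM groups, while the aryl benzyl ether and the phosphonium group are stable and the bromide counter-ion is kept.

Step 5
Reactants: 8 {2-[4-(benzyloxy)-2,6-dihydroxyphenyl]ethyl}triphenylphosphonium bromide; 9 3,4,5-tris(benzyloxy)benzoic acid (2.2 equiv)
Product: 10 {2-[4-(benzyloxy)-2,6-bis{[3,4,5-tris(benzyloxy)benzoyl]oxy}phenyl]ethyl}triphenylphosphonium bromide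
Conditions: DCC, DMAP (cat.), CH2Cl2, 0 °C to rt
Reagents that add atoms: none
Why: Steglich esterification of both equivalent phenols gives the symmetric bis-gallate; neither DMAP nor the phenoxide is basic enough to form the ylide.

Step 6
Reactants: 10 {2-[4-(benzyloxy)-2,6-bis{[3,4,5-tris(benzyloxy)benzoyl]oxy}phenyl]ethyl}triphenylphosphonium bromide
Product: 12 7-(benzyloxy)-2-[3,4,5-tris(benzyloxy)phenyl]-4H-chromen-5-yl 3,4,5-tris(benzyloxy)benzoate, via phosphonium ylide 11 (not isolated)
Conditions: NaN(SiMe3)2 (1.0 equiv), THF, −78 °C; then toluene, 80 °C, high dilution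
Reagents that add atoms: none
Why: Deprotonation of the P-bound CH2 gives ylide 11, whose carbanionic C3 attacks the carbonyl carbon of one ortho gallate ester (the future C2); the resulting oxaphosphetane loses Ph3P=O and leaves the C2=C3 enol ether, which is the intramolecular Wittig olefination of aryl esters used to make benzofurans, indoles and 4H-chromenes from ω-(o-acyloxyaryl)alkylphosphonium salts. Ring C (C3, C4, C4a, C8a, O1, C2) closes by a 6-exo-trig attack of C3 on the C2 carbonyl, followed by cycloreversion of the four-membered P–O ring. No stereocentre is formed: C2 and C3 emerge as the two ends of an enol ether, the oxidation level from which both are set together in step 9. The selectivity needed is reaction of exactly one of the two esters; it is secured because there is one ylide per molecule and the two esters are homotopic, so either closure gives 12 and the untouched ester is the 5-O-gallate of the target. If the tetrahedral adduct instead expels the phenoxide (acyl transfer to carbon), the keto-phosphonium phenoxide can re-close to the same hemiketal at 80 °C and is drawn to 12 by the irreversible loss of Ph3P=O. One equivalent of a non-nucleophilic amide base at high dilution limits ester cleavage, intermolecular acylation and base-induced migration of the double bond towards ring A.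

Step 7
Reactants: 12 7-(benzyloxy)-2-[3,4,5-tris(benzyloxy)phenyl]-4H-chromen-5-yl 3,4,5-tris(benzyloxy)benzoate
Product: 13 rac-(2R,3S)-7-(benzyloxy)-3-hydroxy-2-[3,4,5-tris(benzyloxy)phenyl]chroman-5-yl 3,4,5-tris(benzyloxy)benzoate (2,3-trans)
Conditions: BH3·THF, THF, 0 °C to rt; then Me3NO·2H2O, THF, 60 °C
Reagents that add atoms: trimethylamine N-oxide, C[N+](C)(C)[O-]
Why: Syn hydroboration of the enol ether puts boron on C3 (β to O1) and hydrogen on C2, and oxidation with retention gives the racemic 2,3-trans alcohol; the amine oxide is used because alkaline peroxide would cleave the aryl ester.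

Step 8
Reactants: 13 rac-(2R,3S)-7-(benzyloxy)-3-hydroxy-2-[3,4,5-tris(benzyloxy)phenyl]chroman-5-yl 3,4,5-tris(benzyloxy)benzoate
Product: 14 rac-7-(benzyloxy)-3-oxo-2-[3,4,5-tris(benzyloxy)phenyl]chroman-5-yl 3,4,5-tris(benzyloxy)benzoate
Conditions: Dess–Martin periodinane, CH2Cl2, rt
Reagents that add atoms: none
Why: Dess–Martin oxidation of the secondary alcohol under neutral conditions gives the flavan-3-one, whose C2–H (α to the ketone, benzylic and α to O1) is configurationally labile, which step 9 exploits.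

Step 9
Reactants: 14 rac-7-(benzyloxy)-3-oxo-2-[3,4,5-tris(benzyloxy)phenyl]chroman-5-yl 3,4,5-tris(benzyloxy)benzoate
Product: 15 (2R,3R)-7-(benzyloxy)-3-hydroxy-2-[3,4,5-tris(benzyloxy)phenyl]chroman-5-yl 3,4,5-tris(benzyloxy)benzoate (2,3-cis)
Conditions: RuCl[(R,R)-TsDPEN](p-cymene) (2 mol %), HCO2H/Et3N (5:2), CH2Cl2, 30 °C
Reagents that add atoms: none
Why: Noyori–Ikariya transfer hydrogenation under dynamic kinetic resolution: C2 epimerises through the enol faster than the ketone is reduced, and the catalyst is expected to reduce the (2R) ketone with hydride delivery to C3 anti to the 2-aryl group, so C2 is set by the resolution and C3 by catalyst control, giving the cis (2R,3R) alcohol.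

Step 10
Reactants: 15 (2R,3R)-7-(benzyloxy)-3-hydroxy-2-[3,4,5-tris(benzyloxy)phenyl]chroman-5-yl 3,4,5-tris(benzyloxy)benzoate; 9 3,4,5-tris(benzyloxy)benzoic acid
Product: 16 (2R,3R)-7-(benzyloxy)-2-[3,4,5-tris(benzyloxy)phenyl]chromane-3,5-diyl bis[3,4,5-tris(benzyloxy)benzoate]
Conditions: DCC, DMAP, CH2Cl2, rt
Reagents that add atoms: none
Why: Steglich esterification of the axial 3-OH proceeds with retention at C3 and under conditions too mild to epimerise C2.

Step 11
Reactants: 16 (2R,3R)-7-(benzyloxy)-2-[3,4,5-tris(benzyloxy)phenyl]chromane-3,5-diyl bis[3,4,5-tris(benzyloxy)benzoate]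
Product: 17 epigallocatechin 3,5-digallate
Conditions: H2 (1 atm), Pd(OH)2/C, THF/MeOH, rt
Reagents that add atoms: none
Why: Hydrogenolysis cleaves the ten primary benzyl ethers, while the esters and the hindered ring ether C2–O1 are expected to survive these neutral, mild conditions.

## Compound list

1 | phloroglucinol (benzene-1,3,5-triol) | Oc1cc(O)cc(O)c1 | starting material
2 | 5-(benzyloxy)benzene-1,3-diol | Oc1cc(O)cc(OCc2ccccc2)c1 | intermediate
3 | 1-(benzyloxy)-3,5-bis(methoxymethoxy)benzene | COCOc1cc(OCOC)cc(OCc2ccccc2)c1 | intermediate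
4 | vinyltriphenylphosphonium bromide | C=C[P+](c1ccccc1)(c1ccccc1)c1ccccc1.[Br-] | starting material
5 | [4-(benzyloxy)-2,6-bis(methoxymethoxy)phenyl]lithium | [Li]c1c(OCOC)cc(OCc2ccccc2)cc1OCOC | intermediate (not isolated)
6 | {2-[4-(benzyloxy)-2,6-bis(methoxymethoxy)phenyl]ethylidene}triphenylphosphorane | COCOc1cc(OCc2ccccc2)cc(OCOC)c1CC=P(c1ccccc1)(c1ccccc1)c1ccccc1 | intermediate (not isolated)
7 | {2-[4-(benzyloxy)-2,6-bis(methoxymethoxy)phenyl]ethyl}triphenylphosphonium bromide | COCOc1cc(OCc2ccccc2)cc(OCOC)c1CC[P+](c1ccccc1)(c1ccccc1)c1ccccc1.[Br-] | intermediate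
8 | {2-[4-(benzyloxy)-2,6-dihydroxyphenyl]ethyl}triphenylphosphonium bromide | Oc1cc(OCc2ccccc2)cc(O)c1CC[P+](c1ccccc1)(c1ccccc1)c1ccccc1.[Br-] | intermediate
9 | 3,4,5-tris(benzyloxy)benzoic acid | OC(=O)c1cc(OCc2ccccc2)c(OCc2ccccc2)c(OCc2ccccc2)c1 | starting material
10 | {2-[4-(benzyloxy)-2,6-bis{[3,4,5-tris(benzyloxy)benzoyl]oxy}phenyl]ethyl}triphenylphosphonium bromide | O=C(Oc1cc(OCc2ccccc2)cc(OC(=O)c2cc(OCc3ccccc3)c(OCc3ccccc3)c(OCc3ccccc3)c2)c1CC[P+](c1ccccc1)(c1ccccc1)c1ccccc1)c1cc(OCc2ccccc2)c(OCc2ccccc2)c(OCc2ccccc2)c1.[Br-] | intermediate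
11 | {2-[4-(benzyloxy)-2,6-bis{[3,4,5-tris(benzyloxy)benzoyl]oxy}phenyl]ethylidene}triphenylphosphorane | O=C(Oc1cc(OCc2ccccc2)cc(OC(=O)c2cc(OCc3ccccc3)c(OCc3ccccc3)c(OCc3ccccc3)c2)c1CC=P(c1ccccc1)(c1ccccc1)c1ccccc1)c1cc(OCc2ccccc2)c(OCc2ccccc2)c(OCc2ccccc2)c1 | intermediate (not isolated)
12 | 7-(benzyloxy)-2-[3,4,5-tris(benzyloxy)phenyl]-4H-chromen-5-yl 3,4,5-tris(benzyloxy)benzoate | O=C(Oc1cc(OCc2ccccc2)cc2c1CC=C(c1cc(OCc3ccccc3)c(OCc3ccccc3)c(OCc3ccccc3)c1)O2)c1cc(OCc2ccccc2)c(OCc2ccccc2)c(OCc2ccccc2)c1 | intermediate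
13 | rac-(2R,3S)-7-(benzyloxy)-3-hydroxy-2-[3,4,5-tris(benzyloxy)phenyl]chroman-5-yl 3,4,5-tris(benzyloxy)benzoate (trans; racemate, one enantiomer drawn) | O=C(Oc1cc(OCc2ccccc2)cc2c1C[C@H](O)[C@@H](c1cc(OCc3ccccc3)c(OCc3ccccc3)c(OCc3ccccc3)c1)O2)c1cc(OCc2ccccc2)c(OCc2ccccc2)c(OCc2ccccc2)c1 | intermediate
14 | rac-7-(benzyloxy)-3-oxo-2-[3,4,5-tris(benzyloxy)phenyl]chroman-5-yl 3,4,5-tris(benzyloxy)benzoate (racemic at C2) | O=C(Oc1cc(OCc2ccccc2)cc2c1CC(=O)C(c1cc(OCc3ccccc3)c(OCc3ccccc3)c(OCc3ccccc3)c1)O2)c1cc(OCc2ccccc2)c(OCc2ccccc2)c(OCc2ccccc2)c1 | intermediate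
15 | (2R,3R)-7-(benzyloxy)-3-hydroxy-2-[3,4,5-tris(benzyloxy)phenyl]chroman-5-yl 3,4,5-tris(benzyloxy)benzoate (cis) | O=C(Oc1cc(OCc2ccccc2)cc2c1C[C@@H](O)[C@@H](c1cc(OCc3ccccc3)c(OCc3ccccc3)c(OCc3ccccc3)c1)O2)c1cc(OCc2ccccc2)c(OCc2ccccc2)c(OCc2ccccc2)c1 | intermediate
16 | (2R,3R)-7-(benzyloxy)-2-[3,4,5-tris(benzyloxy)phenyl]chromane-3,5-diyl bis[3,4,5-tris(benzyloxy)benzoate] | O=C(Oc1cc(OCc2ccccc2)cc2c1C[C@@H](OC(=O)c1cc(OCc3ccccc3)c(OCc3ccccc3)c(OCc3ccccc3)c1)[C@@H](c1cc(OCc3ccccc3)c(OCc3ccccc3)c(OCc3ccccc3)c1)O2)c1cc(OCc2ccccc2)c(OCc2ccccc2)c(OCc2ccccc2)c1 | intermediate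
17 | epigallocatechin 3,5-digallate, (2R,3R) | O=C(Oc1cc(O)cc2c1C[C@@H](OC(=O)c1cc(O)c(O)c(O)c1)[C@@H](c1cc(O)c(O)c(O)c1)O2)c1cc(O)c(O)c(O)c1 | target

## Step count and risks

Total step count: 11. Longest linear sequence: 11 steps (1 to 17); 4 and 9 are purchased.

Steps most likely to fail:

**Step 6.** The tetrahedral adduct may collapse with loss of the phenoxide (acyl transfer to carbon) without re-closing, or the base may move the double bond towards ring A. The fallback is ring-closing metathesis, which forms the same C2=C3 bond. It sets out from 3: lithiation as in step 3 and quenching with allyl bromide should give 2-allyl-5-(benzyloxy)-1,3-bis(methoxymethoxy)benzene F1. HCl in MeOH should then give 2-allyl-5-(benzyloxy)benzene-1,3-diol F2, and esterification with 9 (DCC, DMAP) the symmetric diester 2-allyl-5-(benzyloxy)-1,3-phenylene bis[3,4,5-tris(benzyloxy)benzoate] F3. Methylenation of one of the two homotopic ester carbonyls with Cp2TiMe2 in deficiency (toluene, 70 °C, unreacted F3 recycled) should give the mono enol ether 2-allyl-5-(benzyloxy)-3-({1-[3,4,5-tris(benzyloxy)phenyl]ethenyl}oxy)phenyl 3,4,5-tris(benzyloxy)benzoate F4. Second-generation Grubbs catalyst (toluene, 70 °C) should close the ring with loss of ethylene; the route is rejoined at 12.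

**Step 9.** Epimerisation at C2 may be slower than reduction, or hydride may be delivered with the opposite facial sense, because the choice of the (R,R) catalyst rests on a model and not on a close analogue; the antipodal catalyst is the first remedy. The fallback is reagent-controlled hydroboration followed by substrate-controlled reduction. It sets out from 12: hydroboration with monoisopinocampheylborane prepared from (+)-α-pinene (THF, −25 °C, Me3NO work-up) is expected, by analogy with 1-arylcycloalkenes, to give (2R,3S)-7-(benzyloxy)-3-hydroxy-2-[3,4,5-tris(benzyloxy)phenyl]chroman-5-yl 3,4,5-tris(benzyloxy)benzoate F5. Dess–Martin oxidation under base-free conditions should give (2R)-7-(benzyloxy)-3-oxo-2-[3,4,5-tris(benzyloxy)phenyl]chroman-5-yl 3,4,5-tris(benzyloxy)benzoate F6. LiBH(s-Bu)3 (THF, −78 °C) should attack C3 from the face opposite the 2-aryl group to give the cis alcohol; the route is rejoined at 15.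

**Step 3.** The hindered aryllithium may attack phosphorus or abstract a proton in place of conjugate addition. The fallback builds the two-carbon arm stepwise. It sets out from 3: lithiation and opening of oxirane (BF3·OEt2, THF, −78 °C) should give 2-[4-(benzyloxy)-2,6-bis(methoxymethoxy)phenyl]ethanol F7. An Appel reaction (CBr4, PPh3, CH2Cl2, 0 °C) should give 5-(benzyloxy)-2-(2-bromoethyl)-1,3-bis(methoxymethoxy)benzene F8, and heating with PPh3 in MeCN the phosphonium bromide; the route is rejoined at 7.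

## Further compounds

F1 | step 6 | 2-allyl-5-(benzyloxy)-1,3-bis(methoxymethoxy)benzene | COCOc1cc(OCc2ccccc2)cc(OCOC)c1CC=C
F2 | step 6 | 2-allyl-5-(benzyloxy)benzene-1,3-diol | Oc1cc(OCc2ccccc2)cc(O)c1CC=C
F3 | step 6 | 2-allyl-5-(benzyloxy)-1,3-phenylene bis[3,4,5-tris(benzyloxy)benzoate] | C=CCc1c(OC(=O)c2cc(OCc3ccccc3)c(OCc3ccccc3)c(OCc3ccccc3)c2)cc(OCc2ccccc2)cc1OC(=O)c1cc(OCc2ccccc2)c(OCc2ccccc2)c(OCc2ccccc2)c1
F4 | step 6 | 2-allyl-5-(benzyloxy)-3-({1-[3,4,5-tris(benzyloxy)phenyl]ethenyl}oxy)phenyl 3,4,5-tris(benzyloxy)benzoate | C=CCc1c(OC(=C)c2cc(OCc3ccccc3)c(OCc3ccccc3)c(OCc3ccccc3)c2)cc(OCc2ccccc2)cc1OC(=O)c1cc(OCc2ccccc2)c(OCc2ccccc2)c(OCc2ccccc2)c1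
F5 | step 9 | (2R,3S)-7-(benzyloxy)-3-hydroxy-2-[3,4,5-tris(benzyloxy)phenyl]chroman-5-yl 3,4,5-tris(benzyloxy)benzoate (single enantiomer) | O=C(Oc1cc(OCc2ccccc2)cc2c1C[C@H](O)[C@@H](c1cc(OCc3ccccc3)c(OCc3ccccc3)c(OCc3ccccc3)c1)O2)c1cc(OCc2ccccc2)c(OCc2ccccc2)c(OCc2ccccc2)c1
F6 | step 9 | (2R)-7-(benzyloxy)-3-oxo-2-[3,4,5-tris(benzyloxy)phenyl]chroman-5-yl 3,4,5-tris(benzyloxy)benzoate | O=C(Oc1cc(OCc2ccccc2)cc2c1CC(=O)[C@@H](c1cc(OCc3ccccc3)c(OCc3ccccc3)c(OCc3ccccc3)c1)O2)c1cc(OCc2ccccc2)c(OCc2ccccc2)c(OCc2ccccc2)c1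
F7 | step 3 | 2-[4-(benzyloxy)-2,6-bis(methoxymethoxy)phenyl]ethanol | COCOc1cc(OCc2ccccc2)cc(OCOC)c1CCO
F8 | step 3 | 5-(benzyloxy)-2-(2-bromoethyl)-1,3-bis(methoxymethoxy)benzene | COCOc1cc(OCc2ccccc2)cc(OCOC)c1CCBr
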